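## Retrosynthetic overview

1. The C-8 ketone is unmasked last from a C-8 methyl enol ether; the 4-pyridone ring (formed second) comes from a 1,3,5-triketone and ammonia.
2. The triketone comes from two enolate C-acylations of a 2-methoxycyclohex-2-enone: methoxyacetyl at C-4a, then acetyl at C-3.
3. The 2-methoxy enone comes from a 5-alkylcyclohex-2-enone by epoxidation and methoxide opening.
4. The key C-4a–C-5 bond and the C-5 stereocentre come from an amine-catalysed asymmetric Michael addition of an acetoacetate ester to an (E)-enal; aldol condensation and decarboxylation in the same flask close the carbocycle (formed first).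
5. The enal comes from a 6-arylhexanol by oxidation and Wittig homologation.

Assumption: the five starting materials and either enantiomer of the silyl prolinol catalyst are purchased.

## Route

Step 1
Reactants: 1 6-phenylhexan-1-ol
Product: 2 6-phenylhexanal
Conditions: 2,2,6,6-tetramethylpiperidin-1-oxyl (10 mol%), PhI(OAc)2 (1.1 equiv), CH2Cl2, rt
Reagents that add atoms: none
Why: Oxoammonium-mediated alcohol oxidation stops at the aldehyde for an unhindered primary alcohol and touches nothing else.

Step 2
Reactants: 2 6-phenylhexanal; 3 2-(triphenyl-λ5-phosphanylidene)acetaldehyde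
Product: 4 (E)-8-phenyloct-2-enal
Conditions: toluene, 80 °C
Reagents that add atoms: none
Why: Wittig olefination with a formyl-stabilised ylide gives the E-enal selectively and adds the two carbons that become C-6 and C-7.

Step 3
Reactants: 4 (E)-8-phenyloct-2-enal; 5 tert-butyl 3-oxobutanoate
Product: 9 (S)-5-(5-phenylpentyl)cyclohex-2-en-1-one, via Michael adduct keto aldehyde 6 (not isolated), via cyclohexenone tert-butyl ester 7 (not isolated), via cyclohexenone carboxylic acid 8 (not isolated)
Conditions: (R)-2-{bis[3,5-bis(trifluoromethyl)phenyl](trimethylsilyloxy)methyl}pyrrolidine (10 mol%), neat, rt; then p-toluenesulfonic acid monohydrate (20 mol%), toluene, 80 °C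
Reagents that add atoms: none
Why: Iminium-ion organocatalytic Michael addition in which the (R)-pyrrolidine forms an E-iminium ion with 4 whose one face is blocked by the silyloxy-diarylmethyl group, so the ketoester adds to the open face of C-3 to give the 3S adduct (C-5 of the target), after which acid brings about intramolecular aldol condensation, tert-butyl ester cleavage and decarboxylation.

Step 4
Reactants: 9 (S)-5-(5-phenylpentyl)cyclohex-2-en-1-one
Product: 10 (4S)-4-(5-phenylpentyl)-7-oxabicyclo[4.1.0]heptan-2-one (mixture of epoxide diastereomers)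
Conditions: 30% aq. H2O2, NaOH (0.2 equiv), MeOH, 0 °C
Reagents that add atoms: hydrogen peroxide, OO
Why: Weitz–Scheffer nucleophilic epoxidation, in which hydroperoxide adds to the unhindered enone β-carbon and the enolate closes the epoxide (mainly anti to the C-5 chain), the two new epoxide centres being erased in step 5.

Step 5
Reactants: 10 (4S)-4-(5-phenylpentyl)-7-oxabicyclo[4.1.0]heptan-2-one
Product: 12 (S)-2-methoxy-5-(5-phenylpentyl)cyclohex-2-en-1-one, via methoxy hydroxy ketone 11 (not isolated)
Conditions: NaOMe (0.5 equiv), MeOH, reflux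
Reagents that add atoms: methanol, CO
Why: Methoxide opens the epoxy ketone by SN2 attack at the carbonyl-activated α-carbon and E1cB loss of the β-hydroxyl gives the 2-methoxy enone (diosphenol methyl ether), which fixes the future C-8 oxygen regiospecifically and leaves C-5 untouched.

Step 6
Reactants: 12 (S)-2-methoxy-5-(5-phenylpentyl)cyclohex-2-en-1-one; 13 N,2-dimethoxy-N-methylacetamide
Product: 15 (5S)-2-methoxy-6-(2-methoxyacetyl)-5-(5-phenylpentyl)cyclohex-2-en-1-one (C-6 epimers/enol forms), via lithium dienolate 14 (not isolated)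
Conditions: LiN(iPr)2 (1.1 equiv), THF, −78 °C; then 13, −78 to 0 °C; AcOH quench
Reagents that add atoms: none
Why: Crossed Claisen-type C-acylation of a kinetic lithium enolate with a Weinreb amide, in which C-6 is the only sp3 α-carbon of 12, the chelated adduct collapses to the 1,3-diketone only on quench, and the new C-6 centre is labile and later becomes sp2.

Step 7
Reactants: 15 (5S)-2-methoxy-6-(2-methoxyacetyl)-5-(5-phenylpentyl)cyclohex-2-en-1-one; 16 N-methoxy-N-methylacetamide
Product: 18 2-methoxy-1-[(6S)-3-methoxy-2-oxo-6-(5-phenylpentyl)cyclohex-3-en-1-yl]butane-1,3-dione (epimers/enol forms), via dilithium dianion 17 (not isolated)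
Conditions: LiN(iPr)2 (3.2 equiv), THF, −78 to −20 °C; then 16, −20 °C to rt; AcOH quench
Reagents that add atoms: none
Why: Harris-type γ-acylation of a 1,3-diketone dianion, in which the base removes the central C–H and then a proton from the methoxy-bearing CH2 (the only other α-C–H), and this more nucleophilic terminus is acetylated to the 1,3,5-triketone, whose new CH(OMe) centre is erased in step 8.

Step 8
Reactants: 18 2-methoxy-1-[(6S)-3-methoxy-2-oxo-6-(5-phenylpentyl)cyclohex-3-en-1-yl]butane-1,3-dione
Product: 20 (S)-3,8-dimethoxy-2-methyl-5-(5-phenylpentyl)-5,6-dihydroquinolin-4(1H)-one, via enaminone 19 (not isolated)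
Conditions: NH3 (7 M in MeOH), sealed tube, 60 °C
Reagents that add atoms: ammonia, N
Why: Classical 1,3,5-triketone-to-4-pyridone condensation, in which ammonia forms the enaminone at the acetyl carbonyl and the nitrogen then condenses with the ring carbonyl, aromatisation making the outcome independent of which terminal carbonyl reacts first.

Step 9
Reactants: 20 (S)-3,8-dimethoxy-2-methyl-5-(5-phenylpentyl)-5,6-dihydroquinolin-4(1H)-one
Product: 21 (S)-3-methoxy-2-methyl-5-(5-phenylpentyl)-1,5,6,7-tetrahydroquinoline-4,8-dione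
Conditions: 2 M aq. HCl, THF, 40 °C
Reagents that add atoms: water, O
Why: Acid-catalysed enol ether hydrolysis (C-7 protonation, hydration of the oxocarbenium ion, loss of methanol) unmasks the C-8 ketone while the aryl methyl ether at C-3 and the C-5 centre, which is not α to a carbonyl, stay intact.

## Compound list

1 | 6-phenylhexan-1-ol | OCCCCCCc1ccccc1 | starting material
2 | 6-phenylhexanal | O=CCCCCCc1ccccc1 | intermediate
3 | 2-(triphenyl-λ5-phosphanylidene)acetaldehyde | O=CC=P(c1ccccc1)(c1ccccc1)c1ccccc1 | starting material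
4 | (E)-8-phenyloct-2-enal | O=C/C=C/CCCCCc1ccccc1 | intermediate
5 | tert-butyl 3-oxobutanoate | CC(=O)CC(=O)OC(C)(C)C | starting material
6 | tert-butyl (3S)-2-acetyl-5-oxo-3-(5-phenylpentyl)pentanoate (C-2 epimers) | CC(=O)C(C(=O)OC(C)(C)C)[C@@H](CCCCCc1ccccc1)CC=O | intermediate
7 | tert-butyl (6S)-2-oxo-6-(5-phenylpentyl)cyclohex-3-ene-1-carboxylate (C-1 epimers) | CC(C)(C)OC(=O)C1[C@@H](CCCCCc2ccccc2)CC=CC1=O | intermediate
8 | (6S)-2-oxo-6-(5-phenylpentyl)cyclohex-3-ene-1-carboxylic acid (C-1 epimers) | OC(=O)C1[C@@H](CCCCCc2ccccc2)CC=CC1=O | intermediate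
9 | (S)-5-(5-phenylpentyl)cyclohex-2-en-1-one | O=C1C[C@@H](CCCCCc2ccccc2)CC=C1 | intermediate
10 | (4S)-4-(5-phenylpentyl)-7-oxabicyclo[4.1.0]heptan-2-one (epoxide diastereomers) | O=C1C[C@@H](CCCCCc2ccccc2)CC2OC12 | intermediate
11 | (5S)-3-hydroxy-2-methoxy-5-(5-phenylpentyl)cyclohexan-1-one (diastereomers) | O=C1C[C@@H](CCCCCc2ccccc2)CC(O)C1OC | intermediate
12 | (S)-2-methoxy-5-(5-phenylpentyl)cyclohex-2-en-1-one | O=C1C[C@@H](CCCCCc2ccccc2)CC=C1OC | intermediate
13 | N,2-dimethoxy-N-methylacetamide | COCC(=O)N(C)OC | starting material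
14 | lithium (3S)-6-methoxy-3-(5-phenylpentyl)cyclohexa-1,5-dien-1-olate | [Li+].[O-]C1=C[C@@H](CCCCCc2ccccc2)CC=C1OC | intermediate
15 | (5S)-2-methoxy-6-(2-methoxyacetyl)-5-(5-phenylpentyl)cyclohex-2-en-1-one (C-6 epimers/enol forms) | COCC(=O)C1[C@@H](CCCCCc2ccccc2)CC=C(OC)C1=O | intermediate
16 | N-methoxy-N-methylacetamide | CC(=O)N(C)OC | starting material
17 | dilithium dianion of 15 (oxido groups on the ring carbonyl carbon and the side-chain carbonyl carbon, carbanion terminus CH(OMe)) | [Li+].[Li+].[O-]C(=COC)C1=C([O-])C(OC)=CC[C@@H]1CCCCCc1ccccc1 | intermediate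
18 | 2-methoxy-1-[(6S)-3-methoxy-2-oxo-6-(5-phenylpentyl)cyclohex-3-en-1-yl]butane-1,3-dione (epimers/enol forms) | CC(=O)C(OC)C(=O)C1[C@@H](CCCCCc2ccccc2)CC=C(OC)C1=O | intermediate
19 | 3-amino-2-methoxy-1-[(6S)-3-methoxy-2-oxo-6-(5-phenylpentyl)cyclohex-3-en-1-yl]but-2-en-1-one | CC(N)=C(OC)C(=O)C1[C@@H](CCCCCc2ccccc2)CC=C(OC)C1=O | intermediate
20 | (S)-3,8-dimethoxy-2-methyl-5-(5-phenylpentyl)-5,6-dihydroquinolin-4(1H)-one | COc1c(C)[nH]c2c(c1=O)[C@@H](CCCCCc1ccccc1)CC=C2OC | intermediate
21 | (S)-3-methoxy-2-methyl-5-(5-phenylpentyl)-1,5,6,7-tetrahydroquinoline-4,8-dione | COc1c(C)[nH]c2c(c1=O)[C@@H](CCCCCc1ccccc1)CCC2=O | target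

## Step count and risks

Total steps: 9. Longest linear sequence: 9 steps (1 to 21); the route is fully linear.

**Step 7 (most likely to fail).** The second deprotonation must occur at a carbon that carries OMe, and incomplete dianion formation or O-acylation would give little 18. The fallback sets out from 12 and comes back at 20, fixing nitrogen on the ring carbon through an isoxazole instead of using a triketone. Ketone 12 is condensed with NH2OH·HCl and NaOAc in EtOH to (5S)-2-methoxy-5-(5-phenylpentyl)cyclohex-2-en-1-one oxime F1. Double deprotonation of the oxime (LiN(iPr)2, 2.2 equiv, THF, 0 °C), C-acylation at C-6 with 13 and cyclodehydration (MsCl, Et3N) give (4S)-7-methoxy-3-(methoxymethyl)-4-(5-phenylpentyl)-4,5-dihydro-2,1-benzoxazole F2. Mo(CO)6 in wet MeCN at 80 °C cleaves the N–O bond to 1-[(6S)-2-amino-3-methoxy-6-(5-phenylpentyl)cyclohexa-1,3-dien-1-yl]-2-methoxyethan-1-one F3. AcCl in pyridine gives N-[(3S)-6-methoxy-2-(2-methoxyacetyl)-3-(5-phenylpentyl)cyclohexa-1,5-dien-1-yl]acetamide F4. KOtBu in t-BuOH at 80 °C then closes the pyridone by Camps-type aldol condensation of the methoxyacetyl CH2 onto the acetamide carbonyl, giving 20.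

**Step 5.** Methoxide may open the epoxide slowly, or the epoxy ketone may isomerise to the diosphenol, whose O-methylation would not be regioselective. The fallback sets out from 4 and comes back at 12, bringing the C-8 oxygen in with the Michael donor. Enal 4 and methyl 4-methoxy-3-oxobutanoate, with the same pyrrolidine catalyst as in step 3, give methyl (3S)-2-(2-methoxyacetyl)-5-oxo-3-(5-phenylpentyl)pentanoate F5. p-Toluenesulfonic acid in toluene at 80 °C closes the ring by aldol condensation through the methoxy-bearing carbon to methyl (6S)-3-methoxy-2-oxo-6-(5-phenylpentyl)cyclohex-3-ene-1-carboxylate F6. LiCl in wet DMSO at 140 °C (Krapcho dealkoxycarbonylation) then gives 12.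

**Step 6.** C-acylation of the dienolate next to the C-5 side chain may be slow, with proton transfer or O-acylation competing. The fallback sets out from 12 and comes back at 15, replacing the acylation by aldol addition and oxidation. Lithium dienolate 14 (from 12, LiN(iPr)2, THF, −78 °C) adds to methoxyacetaldehyde to give (5S)-6-(1-hydroxy-2-methoxyethyl)-2-methoxy-5-(5-phenylpentyl)cyclohex-2-en-1-one F7. Dess–Martin periodinane in CH2Cl2 oxidises the carbinol to 15.

## Further compounds

F1 | step 7 | (5S)-2-methoxy-5-(5-phenylpentyl)cyclohex-2-en-1-one oxime | ON=C1C[C@@H](CCCCCc2ccccc2)CC=C1OC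
F2 | step 7 | (4S)-7-methoxy-3-(methoxymethyl)-4-(5-phenylpentyl)-4,5-dihydro-2,1-benzoxazole | COCc1onc2c1[C@@H](CCCCCc1ccccc1)CC=C2OC
F3 | step 7 | 1-[(6S)-2-amino-3-methoxy-6-(5-phenylpentyl)cyclohexa-1,3-dien-1-yl]-2-methoxyethan-1-one | COCC(=O)C1=C(N)C(OC)=CC[C@@H]1CCCCCc1ccccc1
F4 | step 7 | N-[(3S)-6-methoxy-2-(2-methoxyacetyl)-3-(5-phenylpentyl)cyclohexa-1,5-dien-1-yl]acetamide | COCC(=O)C1=C(NC(C)=O)C(OC)=CC[C@@H]1CCCCCc1ccccc1
F5 | step 5 | methyl (3S)-2-(2-methoxyacetyl)-5-oxo-3-(5-phenylpentyl)pentanoate (C-2 epimers) | COCC(=O)C(C(=O)OC)[C@@H](CCCCCc1ccccc1)CC=O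
F6 | step 5 | methyl (6S)-3-methoxy-2-oxo-6-(5-phenylpentyl)cyclohex-3-ene-1-carboxylate (C-1 epimers) | COC(=O)C1[C@@H](CCCCCc2ccccc2)CC=C(OC)C1=O
F7 | step 6 | (5S)-6-(1-hydroxy-2-methoxyethyl)-2-methoxy-5-(5-phenylpentyl)cyclohex-2-en-1-one (diastereomers) | COCC(O)C1[C@@H](CCCCCc2ccccc2)CC=C(OC)C1=O
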